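**Retrosynthetic overview**
- Feature used: on the tetrahydrofuran ring (O1, C2–C5) the C9H2OH arm on C3 and the C7'H2–aryl arm on C4 are cis to each other and both trans to the C2 aryl. This is the pattern left by a syn addition across C3=C4 of a 2-aryl-2,5-dihydrofuran on the face away from the aryl.
- Late disconnection: C9–OH and C7'H2 are the two ends of a former cyclobutene C9=C7' double bond (ozonolysis, then radical removal of the C7' oxygen).
- Key disconnection: C3–C9 and C4–C7' by gold-catalysed alkyne–alkene [2+2] between (S)-2-(3,4,5-trimethoxyphenyl)-2,5-dihydrofuran and 5-ethynyl-1,2,3-trimethoxybenzene.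
- Early disconnection: C2–aryl by asymmetric Heck arylation of 2,3-dihydrofuran with the aryl triflate.
- Ring order: the oxygen ring is bought; the cyclobutene is the only ring made (step 3) and it is opened again (step 4).

Key step: step 3

Locants: tetrahydrofuran numbering (O1, C2 aryl, C3, C4, C5); C9 is the carbinol carbon on C3 and C7' the benzylic carbon on C4.

Assumption: the sense of induction in the Heck step is taken to follow that known for simple aryl triflates with this ligand class, so the (R)-ligand is used to reach the (S)-product; if the sense were opposite, the enantiomeric ligand would be used.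

Remark on the endgame: the C7' hydroxyl is removed by a radical method, because hydrogenolysis or ionic hydrogenation could also cut the benzylic C2–O1 bond of the ring.

**Route**

Step 1
Reactants: 1 3,4,5-trimethoxyphenol
Product: 2 3,4,5-trimethoxyphenyl trifluoromethanesulfonate
Conditions: Tf2O, pyridine, CH2Cl2, 0 °C
Reagents that add atoms: trifluoromethanesulfonic anhydride, O=S(=O)(OS(=O)(=O)C(F)(F)F)C(F)(F)F
Why: O-sulfonylation of a phenol with triflic anhydride and an amine base is a standard way to make an aryl triflate for cationic Heck chemistry.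

Step 2
Reactants: 2 3,4,5-trimethoxyphenyl trifluoromethanesulfonate, 3 2,3-dihydrofuran
Product: 4 (S)-2-(3,4,5-trimethoxyphenyl)-2,5-dihydrofuran
Conditions: Pd2(dba)3 (zerovalent palladium, 1.5 mol%), (R)-4-tert-butyl-2-[2-(diphenylphosphino)phenyl]-4,5-dihydrooxazole (4 mol%), i-Pr2NEt, THF, 70 °C, 3 in excess
Reagents that add atoms: none
Why: Asymmetric Heck reaction by the cationic pathway, in which the aryl group adds to C2 of the enol ether and the P,N-ligand selects the alkene face (setting C2) and releases the product after the first β-hydride elimination, so the C3=C4 isomer is kept.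

Step 3
Reactants: 4 (S)-2-(3,4,5-trimethoxyphenyl)-2,5-dihydrofuran, 5 5-ethynyl-1,2,3-trimethoxybenzene
Product: 6 (1S,2S,5S)-2,6-bis(3,4,5-trimethoxyphenyl)-3-oxabicyclo[3.2.0]hept-6-ene (cis-fused; C2 aryl anti to the cyclobutene)
Conditions: [(t-BuXPhos)Au(NCMe)]SbF6 (monovalent gold, 5 mol%), CH2Cl2, 23 °C, 5 (2 equiv) added slowly to concentrated 4
Reagents that add atoms: none
Why: Proposed new method: the cationic gold complex binds the terminal alkyne of 5, the C3=C4 bond of 4 attacks the aryl-bearing alkyne carbon to give a cyclopropyl gold carbene, and migration of C3 to the carbene carbon with loss of the gold fragment gives the cyclobutene; the closest known reaction is the gold-catalysed intermolecular [2+2] cycloaddition of terminal arylalkynes with simple alkenes, which has not been shown on a 2,5-dihydrofuran whose double bond is flanked by two allylic C–O bonds. The four-membered ring (C3, C4, C7', C9) closes by this formal [2+2] cycloaddition (cyclopropanation, then ring expansion), which is suprafacial on the alkene, so the ring fusion can only be cis. The two new stereocentres, C3 and C4 of the furan ring (C1 and C5 of the bicycle), are therefore cis to each other, and their sense is set by the C2 aryl group of 4, which shields one face of the nearly flat ring so that the bulky gold–alkyne complex adds from the face carrying only the C2 hydrogen. The step needs regiocontrol (aryl-bearing carbon to C4, terminal carbon to C3) and freedom from cationic 1,2-shifts: the more advanced bond should form between the congested aryl-bearing alkyne carbon and the less hindered C4, remote from the C2 aryl, while the partial positive charge left at C3 is supported by the antiperiplanar C2–aryl bond. Because that charge stays inside the cyclopropyl gold carbene and does not become a free cation, hydride or aryl migration from C2 should not compete, and slow addition of 5 keeps alkyne oligomerisation down.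

Step 4
Reactants: 6 (1S,2S,5S)-2,6-bis(3,4,5-trimethoxyphenyl)-3-oxabicyclo[3.2.0]hept-6-ene
Product: 8 [(2S,3R,4R)-4-[hydroxy(3,4,5-trimethoxyphenyl)methyl]-2-(3,4,5-trimethoxyphenyl)tetrahydrofuran-3-yl]methanol (both C7' epimers), via ozonide 7 (not isolated)
Conditions: O3, CH2Cl2, −78 °C (Sudan Red 7B end point); then NaBH4, MeOH, −78 °C to rt
Reagents that add atoms: ozone, [O-][O+]=O
Why: Ozonolysis (Criegee mechanism) of the strained styrene-type cyclobutene bond is much faster than attack on the methoxyarenes, and NaBH4 reduces the ozonide to the C9 primary and C7' benzylic alcohols in the cold before C3 or C4 can epimerise; the new C7' centre is uncontrolled and is removed in step 7.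

Step 5
Reactants: 8 [(2S,3R,4R)-4-[hydroxy(3,4,5-trimethoxyphenyl)methyl]-2-(3,4,5-trimethoxyphenyl)tetrahydrofuran-3-yl]methanol
Product: 9 (2S,3R,4R)-3-[(tert-butyldimethylsilyloxy)methyl]-4-[hydroxy(3,4,5-trimethoxyphenyl)methyl]-2-(3,4,5-trimethoxyphenyl)tetrahydrofuran
Conditions: TBSCl (1.05 equiv), imidazole, CH2Cl2, 0 °C
Reagents that add atoms: tert-butyldimethylsilyl chloride, CC(C)(C)[Si](C)(C)Cl
Why: Silylation is selective for the unhindered primary C9 hydroxyl over the hindered secondary benzylic C7' hydroxyl.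

Step 6
Reactants: 9 (2S,3R,4R)-3-[(tert-butyldimethylsilyloxy)methyl]-4-[hydroxy(3,4,5-trimethoxyphenyl)methyl]-2-(3,4,5-trimethoxyphenyl)tetrahydrofuran
Product: 10 O-phenyl thionocarbonate of 9 at the C7' oxygen
Conditions: PhOC(S)Cl, pyridine, DMAP (cat.), CH2Cl2, 0 °C to rt
Reagents that add atoms: O-phenyl chlorothionoformate, S=C(Cl)Oc1ccccc1
Why: DMAP-catalysed thioacylation of the one free hydroxyl under non-basic conditions (no silyl migration) gives the radical precursor for a Barton–McCombie deoxygenation.

Step 7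
Reactants: 10 O-phenyl thionocarbonate of 9
Product: 11 (2S,3R,4R)-3-[(tert-butyldimethylsilyloxy)methyl]-4-(3,4,5-trimethoxybenzyl)-2-(3,4,5-trimethoxyphenyl)tetrahydrofuran
Conditions: Bu3SnH, AIBN, toluene, 90 °C
Reagents that add atoms: none
Why: Barton–McCombie deoxygenation, in which the stannyl radical adds to C=S, β-scission gives the stabilised C7' benzylic radical and this takes hydrogen from Bu3SnH; the benzylic C2–O1 ether is inert to these radicals and C4 is untouched because the radical is exocyclic.

Step 8
Reactants: 11 (2S,3R,4R)-3-[(tert-butyldimethylsilyloxy)methyl]-4-(3,4,5-trimethoxybenzyl)-2-(3,4,5-trimethoxyphenyl)tetrahydrofuran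
Product: 12 [(2S,3R,4R)-4-(3,4,5-trimethoxybenzyl)-2-(3,4,5-trimethoxyphenyl)tetrahydrofuran-3-yl]methanol
Conditions: TBAF, THF, 0 °C to rt
Reagents that add atoms: none
Why: Fluoride cleavage of the primary silyl ether leaves the ethers and all three stereocentres unchanged.

**Compound list**
1 | 3,4,5-trimethoxyphenol | COc1cc(O)cc(OC)c1OC | starting material
2 | 3,4,5-trimethoxyphenyl trifluoromethanesulfonate | COc1cc(OS(=O)(=O)C(F)(F)F)cc(OC)c1OC | intermediate
3 | 2,3-dihydrofuran | C1=COCC1 | starting material
4 | (S)-2-(3,4,5-trimethoxyphenyl)-2,5-dihydrofuran | COc1cc([C@@H]2C=CCO2)cc(OC)c1OC | intermediate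
5 | 5-ethynyl-1,2,3-trimethoxybenzene | C#Cc1cc(OC)c(OC)c(OC)c1 | starting material
6 | (1S,2S,5S)-2,6-bis(3,4,5-trimethoxyphenyl)-3-oxabicyclo[3.2.0]hept-6-ene | COc1cc(C2=C[C@H]3[C@@H]2CO[C@@H]3c2cc(OC)c(OC)c(OC)c2)cc(OC)c1OC | intermediate
7 | ozonide of 6 (1,2,4-trioxolane spanning C7' and C9; bridge on either face) | COc1cc(C23OOC(O2)[C@@H]2[C@@H](c4cc(OC)c(OC)c(OC)c4)OC[C@@H]23)cc(OC)c1OC | intermediate
8 | [(2S,3R,4R)-4-[hydroxy(3,4,5-trimethoxyphenyl)methyl]-2-(3,4,5-trimethoxyphenyl)tetrahydrofuran-3-yl]methanol, C7' epimers | COc1cc(C(O)[C@H]2CO[C@H](c3cc(OC)c(OC)c(OC)c3)[C@H]2CO)cc(OC)c1OC | intermediate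
9 | (2S,3R,4R)-3-[(tert-butyldimethylsilyloxy)methyl]-4-[hydroxy(3,4,5-trimethoxyphenyl)methyl]-2-(3,4,5-trimethoxyphenyl)tetrahydrofuran | COc1cc(C(O)[C@H]2CO[C@H](c3cc(OC)c(OC)c(OC)c3)[C@H]2CO[Si](C)(C)C(C)(C)C)cc(OC)c1OC | intermediate
10 | O-phenyl thionocarbonate of 9 at the C7' oxygen | COc1cc(C(OC(=S)Oc2ccccc2)[C@H]2CO[C@H](c3cc(OC)c(OC)c(OC)c3)[C@H]2CO[Si](C)(C)C(C)(C)C)cc(OC)c1OC | intermediate
11 | (2S,3R,4R)-3-[(tert-butyldimethylsilyloxy)methyl]-4-(3,4,5-trimethoxybenzyl)-2-(3,4,5-trimethoxyphenyl)tetrahydrofuran | COc1cc(C[C@H]2CO[C@H](c3cc(OC)c(OC)c(OC)c3)[C@H]2CO[Si](C)(C)C(C)(C)C)cc(OC)c1OC | intermediate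
12 | [(2S,3R,4R)-4-(3,4,5-trimethoxybenzyl)-2-(3,4,5-trimethoxyphenyl)tetrahydrofuran-3-yl]methanol | COc1cc(C[C@H]2CO[C@H](c3cc(OC)c(OC)c(OC)c3)[C@H]2CO)cc(OC)c1OC | target

**Count**
Total steps: 8. Longest linear sequence: 8 steps (1 to 12); 3 and 5 are bought.

**Steps most likely to fail**

Step 3. The C3=C4 bond, deactivated by two allylic C–O bonds, may be too weak a nucleophile for the gold-bound alkyne, so that alkyne oligomerisation or arylation of the activated alkyne by a trimethoxyphenyl ring takes over. The ring expansion may also go with the reverse regiochemistry, or positive charge at C3 may set off a 1,2-shift from C2 or opening of the allylic, benzylic C2–O1 bond.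
Fallback (known chemistry; sets out from 4, comes back at 6): the four-membered ring is built by a concerted ketene cycloaddition and the aryl group is added afterwards.
- Dichloroketene (Cl3CCOCl, Zn–Cu couple, DME/Et2O) should add to C3=C4 of 4 anti to the aryl group, the ketene carbonyl carbon going to the less hindered C4, to give (1S,2S,5R)-7,7-dichloro-2-(3,4,5-trimethoxyphenyl)-3-oxabicyclo[3.2.0]heptan-6-one F1.
- Zn in AcOH removes both chlorines to give (1S,2S,5R)-2-(3,4,5-trimethoxyphenyl)-3-oxabicyclo[3.2.0]heptan-6-one F2; a regioisomeric ketone would be separated here.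
- 3,4,5-Trimethoxyphenylmagnesium bromide with CeCl3 in THF at −78 °C should add from the convex face to give the tertiary alcohol (1S,2S,5R)-2,6-bis(3,4,5-trimethoxyphenyl)-3-oxabicyclo[3.2.0]heptan-6-ol F3.
- Dehydration with the Burgess reagent in toluene toward the C7 methylene gives 6.
- This answers low reactivity and cation-driven shifts; it does not remove the regiochemical question, which would be settled by separation at the ketone stage.

Step 4. Ozone may also attack the two electron-rich arenes, the aryl-substituted ozonide may rearrange instead of being reduced, and the keto-aldehyde stage may epimerise at C4 before reduction.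
Fallback (sets out from 6, comes back at 8): the cleavage is done in stages without ozone.
- OsO4 (cat.) with N-methylmorpholine N-oxide in acetone/water should dihydroxylate the cyclobutene from the convex face to give the cis-diol 2,6-bis(3,4,5-trimethoxyphenyl)-3-oxabicyclo[3.2.0]heptane-6,7-diol (hydroxyls syn to the ring-fusion hydrogens) F4.
- NaIO4 in THF/water cleaves the glycol to (2S,3S,4R)-2-(3,4,5-trimethoxyphenyl)-4-(3,4,5-trimethoxybenzoyl)tetrahydrofuran-3-carbaldehyde F5.
- F5 is reduced at once with NaBH4 in MeOH at 0 °C to 8.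

Step 6. The hindered, electron-rich benzylic carbinol may thioacylate slowly, and the thionocarbonate may ionise, leading to elimination toward a C4=C7' styrene (loss of the C4 stereocentre) or O-to-S rearrangement before the radical step.
Fallback (sets out from 8, comes back at 12; replaces steps 5 to 8): the C7' oxygen is removed by catalytic hydrogenolysis of an ester.
- Ac2O, pyridine and DMAP give the diacetate (2S,3R,4R)-3-(acetoxymethyl)-4-[acetoxy(3,4,5-trimethoxyphenyl)methyl]-2-(3,4,5-trimethoxyphenyl)tetrahydrofuran F6.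
- H2 (1 atm) over Pd/C (zerovalent palladium on carbon) in EtOAc at rt should cleave the benzylic acetate faster than the ring C2–O1 ether; the reaction is stopped at [(2S,3R,4R)-4-(3,4,5-trimethoxybenzyl)-2-(3,4,5-trimethoxyphenyl)tetrahydrofuran-3-yl]methyl acetate F7.
- K2CO3 in MeOH removes the remaining acetate to give 12.

**Further compounds**
F1 | step 3 | (1S,2S,5R)-7,7-dichloro-2-(3,4,5-trimethoxyphenyl)-3-oxabicyclo[3.2.0]heptan-6-one | O=C1C(Cl)(Cl)[C@H]2[C@@H]1CO[C@@H]2c1cc(OC)c(OC)c(OC)c1
F2 | step 3 | (1S,2S,5R)-2-(3,4,5-trimethoxyphenyl)-3-oxabicyclo[3.2.0]heptan-6-one | O=C1C[C@H]2[C@@H]1CO[C@@H]2c1cc(OC)c(OC)c(OC)c1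
F3 | step 3 | (1S,2S,5R)-2,6-bis(3,4,5-trimethoxyphenyl)-3-oxabicyclo[3.2.0]heptan-6-ol, carbinol configuration not fixed | OC1(c2cc(OC)c(OC)c(OC)c2)C[C@H]2[C@@H]1CO[C@@H]2c1cc(OC)c(OC)c(OC)c1
F4 | step 4 | 2,6-bis(3,4,5-trimethoxyphenyl)-3-oxabicyclo[3.2.0]heptane-6,7-diol, cis-diol syn to the ring-fusion hydrogens | COc1cc([C@]2(O)[C@@H](O)[C@H]3[C@@H]2CO[C@@H]3c2cc(OC)c(OC)c(OC)c2)cc(OC)c1OC
F5 | step 4 | (2S,3S,4R)-2-(3,4,5-trimethoxyphenyl)-4-(3,4,5-trimethoxybenzoyl)tetrahydrofuran-3-carbaldehyde | COc1cc(C(=O)[C@H]2CO[C@H](c3cc(OC)c(OC)c(OC)c3)[C@H]2C=O)cc(OC)c1OC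
F6 | step 6 | (2S,3R,4R)-3-(acetoxymethyl)-4-[acetoxy(3,4,5-trimethoxyphenyl)methyl]-2-(3,4,5-trimethoxyphenyl)tetrahydrofuran, C7' epimers | COc1cc(C(OC(C)=O)[C@H]2CO[C@H](c3cc(OC)c(OC)c(OC)c3)[C@H]2COC(C)=O)cc(OC)c1OC
F7 | step 6 | [(2S,3R,4R)-4-(3,4,5-trimethoxybenzyl)-2-(3,4,5-trimethoxyphenyl)tetrahydrofuran-3-yl]methyl acetate | COc1cc(C[C@H]2CO[C@H](c3cc(OC)c(OC)c(OC)c3)[C@H]2COC(C)=O)cc(OC)c1OC
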